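## Analysis of the target

The target is a C–C-linked biflavonoid. One half is a flavanone of the eriodictyol type: a 5,7-dihydroxychroman-4-one (rings A and C) carrying at C2 a catechol ring B (carbons C1'–C6', hydroxyls on C3' and C4'). The other half is the flavone luteolin (rings A', C' and B'), bonded through its C8 to C6' of ring B, the carbon next to C1', which holds the chromanone.

There is one stereocentre, chromanone C2, with R configuration; this is the spatial arrangement opposite to that of the common (2S)-flavanones. The axis C6'–flavone C8 has three ortho substituents (C1' with its chromanone, and the oxygens on flavone C7 and C8a), so it is crowded, and it is drawn without configuration.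

The sensitive groups are eight phenols (two of them air-sensitive catechols, two hydrogen-bonded 5-hydroxyls) and C2 itself. C2 is a benzylic ether carbon β to a ketone, and base epimerises it through retro-oxa-Michael opening to the chalcone. The difficulty is therefore to make a hindered biaryl bond directly beside a base-labile stereocentre.

The strategy rests on ring B. C1' and C6' are adjacent and carry the two halves, and the remaining four carbons C2'–C5', with oxygen on C3' and C4', have the pattern of a 2,3-dioxygenated buta-1,3-diene. C1' and C6' can therefore enter as the two carbons of an alkyne that bridges chromanone C2 and flavone C8, and ring B can be grown between the two halves.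

## Retrosynthetic reasoning

**19 ⇒ 18.** The last bonds cut are the six O–benzyl bonds on rings A, A' and B'. Benzyl is chosen because it leaves by neutral hydrogenolysis, so the free flavanone never meets base, and because it survives the Lewis acid, the quinone oxidant and the low-valent metals used earlier. The ring B catechol is already free in 18.

**18 ⇒ 17 ⇒ 16.** Ring B is taken back to the dihydro level: two hydrogens return to C2' and C5', and the catechol oxygens become trimethylsilyl enol ethers. This exchanges the arene for the 1,2-bis(silyloxy)cyclohexa-1,4-diene 16, the direct product of a [4+2] addition to an alkyne. The forward operation is a dehydrogenation to 17 and solvolysis of its two aryl silyl ethers; it must stop at the catechol and leave C2–H alone.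

**16 ⇒ 13 + 15.** This is the key cut, through C1'–C2' and C5'–C6'. It is made here and not at the biaryl bond or at C2–C1', because those two bonds join crowded or labile positions, whereas after this cut both become bonds to a linear alkyne. One operation then delivers ring B, the hindered biaryl and the aryl–C2 link, and diene 15 is symmetrical, so no regiochemistry arises. In the forward sense an unactivated internal alkyne must add to an electron-rich diene. That does not happen thermally, so a low-valent cobalt catalyst has to mediate it, without base and without ionising the propargylic C2–O bond.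

**13 ⇒ 10 + 6 (through 11 and 12).** The C2–C(sp) bond is cut. This exposes the planar chromone 10 and the terminal alkyne 6. The forward reaction, addition of a copper acetylide to the silylated benzopyrylium ion 11 under a chiral ligand, creates the only stereocentre while the electrophile is still small and unhindered. The product first appears as the silyl enol ether 12, which cannot ring-open, and acid then releases the ketone.

**6 ⇒ 5 ⇒ 3 + 4, and 3 ⇒ 2 ⇒ 1.** The flavone C8–C(sp) bond is cut to the 8-iodide 3 and the silyl-capped acetylene 4 (Sonogashira coupling, then C-desilylation). Iodide 3 comes from electrophilic iodination of the perbenzylated flavone 2, and 2 from luteolin 1. The whole flavone half, with its four oxygens in place, is thus bought; the forward iodination has to choose C8 over C6.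

**10 ⇒ 9 ⇒ 8 ⇒ 7.** The pyranone of 10 is opened at O1–C2 and C2–C3 to the enaminone 9, made from methyl ketone 8 and a one-carbon formamide acetal. Ketone 8 comes from 7 by benzylation of the two hydroxyls that are not locked in the hydrogen bond to the acetyl group.

**15 ⇒ 14.** Two O–Si bonds are cut; the forward step is a double enol silylation of 14.

## Alternatives that were turned down

**Alternative 1:** The benzo ring A' of the flavone is grown onto ring B by a Danheiser benzannulation, forming flavone C8–C8a, C6–C7 and C4a–C8a. Heating cyclobutenone A2 with aryl siloxyalkyne A3 would give the resorcinol monosilyl ether A1 by 4π ring opening to a vinylketene, [2+2] addition to the ynol ether, a second ring opening and 6π closure.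

- In its favour: the crowded axis exists beforehand as an aryl–alkyne bond, the same idea as in the chosen route. The cascade is pericyclic and needs no metal or Lewis acid. The three oxygens of the new ring emerge differentiated and with unambiguous regiochemistry. On that last point it is stronger than the chosen route, whose C8 iodination relies on directing effects.
- Against it: it builds the simplest ring of the target. After A1 the flavone pyranone still has to be made (C-acylation at C4a, introduction of ring B', cyclodehydration), and the ethyl ether at C5 has to be cleaved among other ethers. The whole flavanone, with its stereocentre, must then be raised from the masked aldehyde. The usual chalcone and oxa-Michael sequence runs in base and does not reliably give one enantiomer.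
- Comparison: it is much longer, it makes by synthesis what luteolin 1 supplies, and it leaves the stereocentre to the end. In place of its regiochemical certainty the chosen strategy offers a short route and a stereocentre set early by catalysis.

**Alternative 2:** Flavanone ring A is annulated last onto an enantioenriched dihydropyranone, forming C8–C8a and C4a–C5. Diene A5 would add thermally across the C4a=C8a bond of sulfoxide A6; the sulfinyl group then leaves as its sulfenic acid and the methoxy group as the alcohol, and the new ring aromatises to A4.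

- In its favour: C2 could be set by an asymmetric hetero-Diels–Alder reaction of an aryl aldehyde, which is at least as well established as the copper-catalysed alkynylation used here, so on stereocontrol it is equal or stronger. The sulfoxide fixes the regiochemistry, and A4 needs only hydrogenolysis.
- Against it: A6 already contains the full biaryl, so the tri-ortho-substituted axis must be made by cross-coupling two hindered arenes, which is the central problem left unsolved. The aldehyde for the hetero-Diels–Alder step would carry that biaryl in the ortho position. Installing the sulfinyl group costs steps. The C4a=C8a bond is a β-alkoxy enone and a reluctant partner for an electron-rich diene; under the heat required, the 2-aryl dihydropyranone can open by retro-oxa-Michael reaction and put C2 at risk.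
- Comparison: equal on stereocontrol, weaker on the biaryl bond and on step count. The chosen strategy makes the biaryl as a by-product of ring formation.

**Alternative 3:** The flavone pyranone is made by a carbonylative three-component annulation, forming C4a–C4, C4–C3 and O1–C2. A palladium–phosphine catalyst under carbon monoxide A10 would couple the biaryl iodophenol A8 with arylacetylene A9 to an ynone, and a secondary amine would promote 6-endo closure of the phenol oxygen to give A7.

- In its favour: it is convergent, and this reaction type is widely used for flavones on functionalised substrates. Its precedent is broader than that of the cobalt cycloaddition, so its key step is the safer one.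
- Against it: A8 must already hold the hindered biaryl, exactly one free phenol among three phloroglucinol oxygens, and iodine on one specific carbon. Oxidative addition into an electron-rich, doubly ortho-substituted iodide is slow. Direct coupling followed by 5-endo closure (benzofuran) and 5-exo closure of the ynone (aurone) compete. After A7 the flavanone and its stereocentre are still to be built from the acetal, as in alternative 1.
- Comparison: the chosen route takes the flavone from 1 and needs no pyranone synthesis. In place of the better precedent it offers roughly half the length and a catalytically set stereocentre.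

Key step: step 9

Assumption: the axis C6'–flavone C8 is treated as stereochemically undefined, as drawn; slow rotation would show only as interconverting rotamers of 16–19.

Assumption: the sense of induction of the P,N ligand in step 7 is assigned on the first run, and the antipode that gives the 2R product is used.

## Route

Step 1
Reactants: 1 luteolin
Product: 2 5,7-bis(benzyloxy)-2-[3,4-bis(benzyloxy)phenyl]-4H-chromen-4-one
Conditions: BnBr (6 equiv), K2CO3, nBu4NI (cat.), DMF, 70 °C
Reagents that add atoms: benzyl bromide, BrCc1ccccc1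
Why: Williamson ether synthesis; the three unchelated phenols react first, and the hydrogen-bonded 5-hydroxyl is forced by excess halide, iodide catalysis and heat.

Step 2
Reactants: 2 5,7-bis(benzyloxy)-2-[3,4-bis(benzyloxy)phenyl]-4H-chromen-4-one
Product: 3 5,7-bis(benzyloxy)-2-[3,4-bis(benzyloxy)phenyl]-8-iodo-4H-chromen-4-one
Conditions: NIS (1.1 equiv), TFA (cat.), CH2Cl2/MeCN, 0 °C to rt
Reagents that add atoms: N-iodosuccinimide, O=C1CCC(=O)N1I
Why: Electrophilic aromatic iodination; with every hydroxyl alkylated, C8 (para to the 5-benzyloxy group, ortho to the 7-benzyloxy group) is the most nucleophilic carbon and is less shielded than C6, which lies between two benzyloxy groups, while ring B' is deactivated by the conjugated pyranone.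

Step 3
Reactants: 3 5,7-bis(benzyloxy)-2-[3,4-bis(benzyloxy)phenyl]-8-iodo-4H-chromen-4-one; 4 ethynyltrimethylsilane
Product: 5 5,7-bis(benzyloxy)-2-[3,4-bis(benzyloxy)phenyl]-8-[(trimethylsilyl)ethynyl]-4H-chromen-4-one
Conditions: PdCl2(PPh3)2 (5 mol%, divalent palladium, reduced in the flask to zerovalent palladium), CuI (10 mol%, monovalent copper), Et3N, DMF, 60 °C
Reagents that add atoms: none
Why: Sonogashira coupling; gentle heating compensates for the electron-rich, doubly ortho-substituted iodide, and the silyl cap prevents alkyne homocoupling and double arylation.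

Step 4
Reactants: 5 5,7-bis(benzyloxy)-2-[3,4-bis(benzyloxy)phenyl]-8-[(trimethylsilyl)ethynyl]-4H-chromen-4-one
Product: 6 5,7-bis(benzyloxy)-2-[3,4-bis(benzyloxy)phenyl]-8-ethynyl-4H-chromen-4-one
Conditions: K2CO3 (0.2 equiv), MeOH/THF, rt
Reagents that add atoms: none
Why: Base-catalysed methanolysis of the alkynyl C–Si bond (protodesilylation); the flavone and the benzyl ethers are inert to catalytic carbonate at room temperature.

Step 5
Reactants: 7 2,4,6-trihydroxyacetophenone
Product: 8 1-[2,4-bis(benzyloxy)-6-hydroxyphenyl]ethan-1-one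
Conditions: BnBr (2.2 equiv), K2CO3, acetone, reflux
Reagents that add atoms: benzyl bromide, BrCc1ccccc1
Why: Williamson ether synthesis; after the para and one ortho hydroxyl are alkylated, the remaining ortho hydroxyl is held in a hydrogen bond to the acetyl group and stays free.

Step 6
Reactants: 8 1-[2,4-bis(benzyloxy)-6-hydroxyphenyl]ethan-1-one
Product: 10 5,7-bis(benzyloxy)-4H-chromen-4-one, via enaminone 9 (not isolated)
Conditions: DMF-DMA, toluene, 100 °C; then 2 M HCl, CH2Cl2, 40 °C
Reagents that add atoms: N,N-dimethylformamide dimethyl acetal, COC(OC)N(C)C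
Why: Condensation of the methyl ketone with the amide acetal gives enaminone 9; acid then promotes intramolecular conjugate addition of the phenol and loss of dimethylamine, the standard enaminone route to 2,3-unsubstituted chromones.

Step 7
Reactants: 10 5,7-bis(benzyloxy)-4H-chromen-4-one; 6 5,7-bis(benzyloxy)-2-[3,4-bis(benzyloxy)phenyl]-8-ethynyl-4H-chromen-4-one
Product: 13 (2R)-5,7-bis(benzyloxy)-2-({5,7-bis(benzyloxy)-2-[3,4-bis(benzyloxy)phenyl]-4-oxo-4H-chromen-8-yl}ethynyl)chroman-4-one, via silyloxybenzopyrylium triflate 11 (not isolated), via silyl enol ether 12 (not isolated)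
Conditions: TBSOTf (1.3 equiv), CH2Cl2/toluene, 0 °C; then 6, CuI (10 mol%, monovalent copper), StackPhos (12 mol%, antipode giving 2R), iPr2NEt (2 equiv), −20 °C; then 2 M HCl, THF, 0 °C
Reagents that add atoms: none
Why: Copper-catalysed enantioselective alkynylation of a chromone through its 4-silyloxybenzopyrylium salt: the silyl triflate turns 10 into cation 11, and the copper acetylide formed from 6, CuI and the amine adds to C2 on the face left open by the axially chiral P,N ligand, which sets the C2 stereocentre and gives enol ether 12; acid then releases the ketone without any base, so C2 cannot epimerise by ring opening.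

Step 8
Reactants: 14 butane-2,3-dione
Product: 15 2,3-bis(trimethylsilyloxy)buta-1,3-diene
Conditions: TMSOTf (2.2 equiv), Et3N (2.4 equiv), Et2O, 0 °C to rt; distillation
Reagents that add atoms: trimethylsilyl trifluoromethanesulfonate, C[Si](C)(C)OS(=O)(=O)C(F)(F)F
Why: Double soft enolisation and O-silylation of a 1,2-diketone; the diene is distilled and used fresh because its enol ethers are moisture-sensitive.

Step 9
Reactants: 13 (2R)-5,7-bis(benzyloxy)-2-({5,7-bis(benzyloxy)-2-[3,4-bis(benzyloxy)phenyl]-4-oxo-4H-chromen-8-yl}ethynyl)chroman-4-one; 15 2,3-bis(trimethylsilyloxy)buta-1,3-diene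
Product: 16 (2R)-5,7-bis(benzyloxy)-2-[2-{5,7-bis(benzyloxy)-2-[3,4-bis(benzyloxy)phenyl]-4-oxo-4H-chromen-8-yl}-4,5-bis(trimethylsilyloxy)cyclohexa-1,4-dien-1-yl]chroman-4-one
Conditions: CoBr2(dppe) (20 mol%, divalent cobalt), Zn powder (40 mol%), ZnI2 (40 mol%), 15 (3 equiv), CH2Cl2, rt
Reagents that add atoms: none
Why: Zinc reduces CoBr2(dppe) (divalent cobalt) to a monovalent cobalt species, and ZnI2 removes halide from it so that diene 15 and the alkyne of 13 can both bind; oxidative cyclisation then joins one diene terminus to one alkyne carbon to give a cobaltacycle, and reductive elimination forms the second C–C bond and releases the 1,4-diene. The closest known reaction type is the cobalt-catalysed neutral Diels–Alder reaction of unactivated internal alkynes with 2-silyloxy- and 2,3-disubstituted buta-1,3-dienes. Ring B closes as a six-membered carbocycle in a metal-mediated [4+2] mode through the bonds C1'–C2' and C5'–C6', with C1'=C6' left as the residual alkene. No stereocentre is formed; C2 is a bystander and should keep its R configuration because the medium contains no base and only a substoichiometric, mild Lewis acid. The step needs chemoselectivity for the alkyne over the one enone of 13 (flavone C2=C3–C4=O) and over the chromanone ketone, which is a saturated aryl ketone and not an enone; the flavone alkene is trisubstituted, donor-substituted and part of the pyranone, so it is a poor ligand for the cobalt–diene complex, and ketones do not enter this cycle. The propargylic C2–O bond should survive because its aryloxy oxygen is delocalised into the C4 carbonyl and binds ZnI2 weakly, and both carbonyl groups are too deactivated by their alkoxy donors to undergo Mukaiyama-type addition of the silyl enol ether. The diene is symmetrical, so either orientation gives the same product, and its excess makes up for any enol ether lost to the Lewis acid.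

Step 10
Reactants: 16 (2R)-5,7-bis(benzyloxy)-2-[2-{5,7-bis(benzyloxy)-2-[3,4-bis(benzyloxy)phenyl]-4-oxo-4H-chromen-8-yl}-4,5-bis(trimethylsilyloxy)cyclohexa-1,4-dien-1-yl]chroman-4-one
Product: 18 (2R)-5,7-bis(benzyloxy)-2-[2-{5,7-bis(benzyloxy)-2-[3,4-bis(benzyloxy)phenyl]-4-oxo-4H-chromen-8-yl}-4,5-dihydroxyphenyl]chroman-4-one, via bis(trimethylsilyl) catechol ether 17 (not isolated)
Conditions: DDQ (1.0 equiv), toluene, 0 °C to rt; filtration; then PPTS (cat.), MeOH/THF, rt
Reagents that add atoms: none
Why: Dehydrogenative aromatisation of a 1,4-cyclohexadiene (hydride abstraction from a doubly allylic CH2 by the quinone, then proton loss) gives 17, and acid-catalysed methanolysis cleaves its two aryl silyl ethers; exactly one equivalent of oxidant is used so that none remains when the catechol is freed, and benzyl ethers and C2–H do not react at room temperature.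

Step 11
Reactants: 18 (2R)-5,7-bis(benzyloxy)-2-[2-{5,7-bis(benzyloxy)-2-[3,4-bis(benzyloxy)phenyl]-4-oxo-4H-chromen-8-yl}-4,5-dihydroxyphenyl]chroman-4-one
Product: 19 (2R)-2-{2-[2-(3,4-dihydroxyphenyl)-5,7-dihydroxy-4-oxo-4H-chromen-8-yl]-4,5-dihydroxyphenyl}-5,7-dihydroxychroman-4-one
Conditions: H2 (1 atm), 10% Pd/C, THF/MeOH, rt, under exclusion of air on work-up
Reagents that add atoms: none
Why: Hydrogenolysis of six aryl benzyl ethers under neutral conditions, which leave C2 untouched; at one atmosphere and room temperature the flavone C2=C3 bond (a vinylogous ester) and the cyclic benzylic C2–O1 bond are expected to resist, and the reaction is stopped at full debenzylation.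

## Compound list

1 | luteolin | O=c1cc(-c2ccc(O)c(O)c2)oc2cc(O)cc(O)c12 | starting material
2 | 5,7-bis(benzyloxy)-2-[3,4-bis(benzyloxy)phenyl]-4H-chromen-4-one | O=c1cc(-c2ccc(OCc3ccccc3)c(OCc3ccccc3)c2)oc2cc(OCc3ccccc3)cc(OCc3ccccc3)c12 | intermediate
3 | 5,7-bis(benzyloxy)-2-[3,4-bis(benzyloxy)phenyl]-8-iodo-4H-chromen-4-one | O=c1cc(-c2ccc(OCc3ccccc3)c(OCc3ccccc3)c2)oc2c(I)c(OCc3ccccc3)cc(OCc3ccccc3)c12 | intermediate
4 | ethynyltrimethylsilane | C#C[Si](C)(C)C | starting material
5 | 5,7-bis(benzyloxy)-2-[3,4-bis(benzyloxy)phenyl]-8-[(trimethylsilyl)ethynyl]-4H-chromen-4-one | O=c1cc(-c2ccc(OCc3ccccc3)c(OCc3ccccc3)c2)oc2c(C#C[Si](C)(C)C)c(OCc3ccccc3)cc(OCc3ccccc3)c12 | intermediate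
6 | 5,7-bis(benzyloxy)-2-[3,4-bis(benzyloxy)phenyl]-8-ethynyl-4H-chromen-4-one | O=c1cc(-c2ccc(OCc3ccccc3)c(OCc3ccccc3)c2)oc2c(C#C)c(OCc3ccccc3)cc(OCc3ccccc3)c12 | intermediate
7 | 2,4,6-trihydroxyacetophenone | CC(=O)c1c(O)cc(O)cc1O | starting material
8 | 1-[2,4-bis(benzyloxy)-6-hydroxyphenyl]ethan-1-one | CC(=O)c1c(O)cc(OCc2ccccc2)cc1OCc1ccccc1 | intermediate
9 | (E)-1-[2,4-bis(benzyloxy)-6-hydroxyphenyl]-3-(dimethylamino)prop-2-en-1-one | CN(C)/C=C/C(=O)c1c(O)cc(OCc2ccccc2)cc1OCc1ccccc1 | intermediate (not isolated)
10 | 5,7-bis(benzyloxy)-4H-chromen-4-one | O=c1ccoc2cc(OCc3ccccc3)cc(OCc3ccccc3)c12 | intermediate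
11 | 5,7-bis(benzyloxy)-4-[(tert-butyldimethylsilyl)oxy]chromenylium trifluoromethanesulfonate | CC(C)(C)[Si](C)(C)Oc1cc[o+]c2cc(OCc3ccccc3)cc(OCc3ccccc3)c12.[O-]S(=O)(=O)C(F)(F)F | intermediate (not isolated)
12 | (2R)-5,7-bis(benzyloxy)-4-[(tert-butyldimethylsilyl)oxy]-2-({5,7-bis(benzyloxy)-2-[3,4-bis(benzyloxy)phenyl]-4-oxo-4H-chromen-8-yl}ethynyl)-2H-chromene | CC(C)(C)[Si](C)(C)OC1=C[C@H](C#Cc2c(OCc3ccccc3)cc(OCc3ccccc3)c3c(=O)cc(-c4ccc(OCc5ccccc5)c(OCc5ccccc5)c4)oc23)Oc2cc(OCc3ccccc3)cc(OCc3ccccc3)c21 | intermediate (not isolated)
13 | (2R)-5,7-bis(benzyloxy)-2-({5,7-bis(benzyloxy)-2-[3,4-bis(benzyloxy)phenyl]-4-oxo-4H-chromen-8-yl}ethynyl)chroman-4-one | O=C1C[C@H](C#Cc2c(OCc3ccccc3)cc(OCc3ccccc3)c3c(=O)cc(-c4ccc(OCc5ccccc5)c(OCc5ccccc5)c4)oc23)Oc2cc(OCc3ccccc3)cc(OCc3ccccc3)c21 | intermediate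
14 | butane-2,3-dione | CC(=O)C(C)=O | starting material
15 | 2,3-bis(trimethylsilyloxy)buta-1,3-diene | C=C(O[Si](C)(C)C)C(=C)O[Si](C)(C)C | intermediate
16 | (2R)-5,7-bis(benzyloxy)-2-[2-{5,7-bis(benzyloxy)-2-[3,4-bis(benzyloxy)phenyl]-4-oxo-4H-chromen-8-yl}-4,5-bis(trimethylsilyloxy)cyclohexa-1,4-dien-1-yl]chroman-4-one | O=C1C[C@H](C2=C(c3c(OCc4ccccc4)cc(OCc4ccccc4)c4c(=O)cc(-c5ccc(OCc6ccccc6)c(OCc6ccccc6)c5)oc34)CC(O[Si](C)(C)C)=C(O[Si](C)(C)C)C2)Oc2cc(OCc3ccccc3)cc(OCc3ccccc3)c21 | intermediate
17 | (2R)-5,7-bis(benzyloxy)-2-[2-{5,7-bis(benzyloxy)-2-[3,4-bis(benzyloxy)phenyl]-4-oxo-4H-chromen-8-yl}-4,5-bis(trimethylsilyloxy)phenyl]chroman-4-one | O=C1C[C@H](c2cc(O[Si](C)(C)C)c(O[Si](C)(C)C)cc2-c2c(OCc3ccccc3)cc(OCc3ccccc3)c3c(=O)cc(-c4ccc(OCc5ccccc5)c(OCc5ccccc5)c4)oc23)Oc2cc(OCc3ccccc3)cc(OCc3ccccc3)c21 | intermediate (not isolated)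
18 | (2R)-5,7-bis(benzyloxy)-2-[2-{5,7-bis(benzyloxy)-2-[3,4-bis(benzyloxy)phenyl]-4-oxo-4H-chromen-8-yl}-4,5-dihydroxyphenyl]chroman-4-one | O=C1C[C@H](c2cc(O)c(O)cc2-c2c(OCc3ccccc3)cc(OCc3ccccc3)c3c(=O)cc(-c4ccc(OCc5ccccc5)c(OCc5ccccc5)c4)oc23)Oc2cc(OCc3ccccc3)cc(OCc3ccccc3)c21 | intermediate
19 | (2R)-2-{2-[2-(3,4-dihydroxyphenyl)-5,7-dihydroxy-4-oxo-4H-chromen-8-yl]-4,5-dihydroxyphenyl}-5,7-dihydroxychroman-4-one | O=C1C[C@H](c2cc(O)c(O)cc2-c2c(O)cc(O)c3c(=O)cc(-c4ccc(O)c(O)c4)oc23)Oc2cc(O)cc(O)c21 | target

## Step count and risks

Total step count: 11. Longest linear sequence: 8 steps (steps 1, 2, 3, 4, 7, 9, 10, 11).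

**Step 9 (key step).** The alkyne may fail to bind or to undergo oxidative cyclisation, since one end carries an aryl group with two ortho oxygens and the other a branched propargylic carbon. The many ether and carbonyl oxygens may sequester zinc and cobalt. The Lewis acid may strip silyl groups from the diene or ionise the propargylic C2–O bond, which would erode the configuration.

Fallback, setting out from 13 and returning at 18: butane-2,3-dione 14 would be silylated with TBSOTf and Et3N to 2,3-bis(tert-butyldimethylsilyloxy)buta-1,3-diene F1, whose enol ethers tolerate handling. Alkyne 13 and F1 would be joined under [Rh(cod)(C10H8)]SbF6 (monovalent rhodium; C10H8 is naphthalene) in CH2Cl2 at room temperature. This cationic catalyst type is known for intermolecular [4+2] additions of unactivated alkynes to dienes and needs neither a reductant nor a zinc halide. The product would be (2R)-5,7-bis(benzyloxy)-2-[2-{5,7-bis(benzyloxy)-2-[3,4-bis(benzyloxy)phenyl]-4-oxo-4H-chromen-8-yl}-4,5-bis(tert-butyldimethylsilyloxy)cyclohexa-1,4-dien-1-yl]chroman-4-one F2. DDQ would aromatise it to the isolable bis(tert-butyldimethylsilyl) catechol ether F3, and Et3N·3HF in THF would free catechol 18.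

**Step 7.** Conversion may be low: the 5,7-dialkoxybenzopyrylium ion 11 is a stabilised, weak electrophile, the acetylide from 6 is bulky, and the carbonyl of 6 competes for the silyl triflate. Facial selectivity may also be poor with an alkyne much larger than the usual ones.

Fallback, setting out from 10 and 4 and returning at 13 (it uses iodide 3 directly, so steps 3 and 4 fall away): cation 11 would be treated with the small alkyne 4 under the same copper and ligand system to give (2R)-5,7-bis(benzyloxy)-4-[(tert-butyldimethylsilyl)oxy]-2-[(trimethylsilyl)ethynyl]-2H-chromene F4. Aqueous acid would convert it to (2R)-5,7-bis(benzyloxy)-2-[(trimethylsilyl)ethynyl]chroman-4-one F5. Fluoride buffered with acetic acid (nBu4NF, AcOH, THF, 0 °C) would remove the C-silyl group to give (2R)-5,7-bis(benzyloxy)-2-ethynylchroman-4-one F6. Sonogashira coupling of F6 with 3 (Pd(PPh3)4, zerovalent palladium; CuI, monovalent copper; iPr2NEt, THF, rt) would give 13. Contact with the amine is kept short to limit ring opening at C2.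

**Step 2 (and the forcing benzylation of step 1).** Iodination may be unselective (C6, flavone C3 or ring B' in place of C8). In step 1 the chelated 5-hydroxyl may resist alkylation, or C-benzylation may intervene.

Fallback, setting out from 8 and returning at 3: ketone 8 would be iodinated with NIS ortho to its free phenol to give 1-[4,6-bis(benzyloxy)-2-hydroxy-3-iodophenyl]ethan-1-one F7, with the position of iodine confirmed at this simple stage. Claisen–Schmidt condensation with commercial 3,4-bis(benzyloxy)benzaldehyde (KOH, EtOH) would give (E)-1-[4,6-bis(benzyloxy)-2-hydroxy-3-iodophenyl]-3-[3,4-bis(benzyloxy)phenyl]prop-2-en-1-one F8. Oxidative cyclisation (I2 cat., DMSO, 120 °C) would give 3, in which the only free phenol oxygen becomes O1, so the iodine is necessarily at C8.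

**Step 11.** Over-reduction may occur (saturation of the flavone C2=C3 bond, hydrogenolysis of the benzylic C2–O1 bond). Debenzylation may stall if partly deprotected intermediates precipitate or adsorb on the carbon.

Fallback, setting out from 18 and returning at 19: non-reductive Lewis acid debenzylation with BCl3 and pentamethylbenzene as benzyl cation scavenger in CH2Cl2 at −78 °C. No new compound is formed on the way.

## Further compounds

F1 | step 9 | 2,3-bis(tert-butyldimethylsilyloxy)buta-1,3-diene | C=C(O[Si](C)(C)C(C)(C)C)C(=C)O[Si](C)(C)C(C)(C)C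
F2 | step 9 | (2R)-5,7-bis(benzyloxy)-2-[2-{5,7-bis(benzyloxy)-2-[3,4-bis(benzyloxy)phenyl]-4-oxo-4H-chromen-8-yl}-4,5-bis(tert-butyldimethylsilyloxy)cyclohexa-1,4-dien-1-yl]chroman-4-one | O=C1C[C@H](C2=C(c3c(OCc4ccccc4)cc(OCc4ccccc4)c4c(=O)cc(-c5ccc(OCc6ccccc6)c(OCc6ccccc6)c5)oc34)CC(O[Si](C)(C)C(C)(C)C)=C(O[Si](C)(C)C(C)(C)C)C2)Oc2cc(OCc3ccccc3)cc(OCc3ccccc3)c21
F3 | step 9 | (2R)-5,7-bis(benzyloxy)-2-[2-{5,7-bis(benzyloxy)-2-[3,4-bis(benzyloxy)phenyl]-4-oxo-4H-chromen-8-yl}-4,5-bis(tert-butyldimethylsilyloxy)phenyl]chroman-4-one | O=C1C[C@H](c2cc(O[Si](C)(C)C(C)(C)C)c(O[Si](C)(C)C(C)(C)C)cc2-c2c(OCc3ccccc3)cc(OCc3ccccc3)c3c(=O)cc(-c4ccc(OCc5ccccc5)c(OCc5ccccc5)c4)oc23)Oc2cc(OCc3ccccc3)cc(OCc3ccccc3)c21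
F4 | step 7 | (2R)-5,7-bis(benzyloxy)-4-[(tert-butyldimethylsilyl)oxy]-2-[(trimethylsilyl)ethynyl]-2H-chromene | CC(C)(C)[Si](C)(C)OC1=C[C@H](C#C[Si](C)(C)C)Oc2cc(OCc3ccccc3)cc(OCc3ccccc3)c21
F5 | step 7 | (2R)-5,7-bis(benzyloxy)-2-[(trimethylsilyl)ethynyl]chroman-4-one | O=C1C[C@H](C#C[Si](C)(C)C)Oc2cc(OCc3ccccc3)cc(OCc3ccccc3)c21
F6 | step 7 | (2R)-5,7-bis(benzyloxy)-2-ethynylchroman-4-one | O=C1C[C@H](C#C)Oc2cc(OCc3ccccc3)cc(OCc3ccccc3)c21
F7 | step 2 | 1-[4,6-bis(benzyloxy)-2-hydroxy-3-iodophenyl]ethan-1-one | CC(=O)c1c(O)c(I)c(OCc2ccccc2)cc1OCc1ccccc1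
F8 | step 2 | (E)-1-[4,6-bis(benzyloxy)-2-hydroxy-3-iodophenyl]-3-[3,4-bis(benzyloxy)phenyl]prop-2-en-1-one | O=C(/C=C/c1ccc(OCc2ccccc2)c(OCc2ccccc2)c1)c1c(O)c(I)c(OCc2ccccc2)cc1OCc1ccccc1
F0 | step 11 | none | none
A1 | alternative 1 | 2-[4,5-bis(benzyloxy)-2-(1,3-dioxolan-2-yl)phenyl]-5-ethoxy-3-(triisopropylsilyloxy)phenol | CCOc1cc(O)c(-c2cc(OCc3ccccc3)c(OCc3ccccc3)cc2C2OCCO2)c(O[Si](C(C)C)(C(C)C)C(C)C)c1
A2 | alternative 1 | 3-ethoxycyclobut-2-en-1-one | CCOC1=CC(=O)C1
A3 | alternative 1 | {[4,5-bis(benzyloxy)-2-(1,3-dioxolan-2-yl)phenyl]ethynyloxy}triisopropylsilane | CC(C)[Si](OC#Cc1cc(OCc2ccccc2)c(OCc2ccccc2)cc1C1OCCO1)(C(C)C)C(C)C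
A4 | alternative 2 | (2R)-2-[4,5-bis(benzyloxy)-2-{5,7-bis(benzyloxy)-2-[3,4-bis(benzyloxy)phenyl]-4-oxo-4H-chromen-8-yl}phenyl]-5,7-dihydroxychroman-4-one | O=C1C[C@H](c2cc(OCc3ccccc3)c(OCc3ccccc3)cc2-c2c(OCc3ccccc3)cc(OCc3ccccc3)c3c(=O)cc(-c4ccc(OCc5ccccc5)c(OCc5ccccc5)c4)oc23)Oc2cc(O)cc(O)c21
A5 | alternative 2 | 1-methoxy-1,3-bis(trimethylsilyloxy)buta-1,3-diene | COC(O[Si](C)(C)C)=CC(=C)O[Si](C)(C)C
A6 | alternative 2 | (2R)-2-[4,5-bis(benzyloxy)-2-{5,7-bis(benzyloxy)-2-[3,4-bis(benzyloxy)phenyl]-4-oxo-4H-chromen-8-yl}phenyl]-5-(phenylsulfinyl)-2,3-dihydro-4H-pyran-4-one | O=C1C[C@H](c2cc(OCc3ccccc3)c(OCc3ccccc3)cc2-c2c(OCc3ccccc3)cc(OCc3ccccc3)c3c(=O)cc(-c4ccc(OCc5ccccc5)c(OCc5ccccc5)c4)oc23)OC=C1S(=O)c1ccccc1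
A7 | alternative 3 | 5,7-bis(benzyloxy)-8-[4,5-bis(benzyloxy)-2-(1,3-dioxolan-2-yl)phenyl]-2-[3,4-bis(benzyloxy)phenyl]-4H-chromen-4-one | O=c1cc(-c2ccc(OCc3ccccc3)c(OCc3ccccc3)c2)oc2c(-c3cc(OCc4ccccc4)c(OCc4ccccc4)cc3C3OCCO3)c(OCc3ccccc3)cc(OCc3ccccc3)c12
A8 | alternative 3 | 3,5-bis(benzyloxy)-2-[4,5-bis(benzyloxy)-2-(1,3-dioxolan-2-yl)phenyl]-6-iodophenol | Oc1c(I)c(OCc2ccccc2)cc(OCc2ccccc2)c1-c1cc(OCc2ccccc2)c(OCc2ccccc2)cc1C1OCCO1
A9 | alternative 3 | 1,2-bis(benzyloxy)-4-ethynylbenzene | C#Cc1ccc(OCc2ccccc2)c(OCc2ccccc2)c1
A10 | alternative 3 | carbon monoxide | [C-]#[O+]
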